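## Retrosynthetic overview

1. Numbering: rings A/C are the chromen-4-one, ring B is the pendant arene C1'–C6', and ring D is the dimethylpyran O–C2''(Me)2–C3''=C4''. The target comes from its 7,2'-bis-MOM ether by acid methanolysis as the last step.
2. Ring D is disconnected at C3''=C4'' and at O–C2'' together. This gives a ring-B salicylaldehyde (C3'-CHO, free C4'-OH, C2'-OMOM) and 2-methylprop-1-enylboronic acid, joined by an amine-catalysed Petasis borono-Mannich / amine loss / oxa-6π electrocyclisation cascade.
3. Enabling feature: the ortho pair C4'-OH / C3'-CHO on ring B. The phenol oxygen binds boron and delivers the alkenyl group to the neighbouring iminium carbon, then becomes the carbonyl of the oxatriene O=C4'–C3'=C4''H–C3''H=C2''Me2, which closes. C5'-OMe and C2'-OMOM flank this pair, so no other oxygen can take part.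
4. The C3–C1' bond is made by Suzuki–Miyaura coupling of a ring-B pinacol boronate with 3-iodo-7-(MOM-oxy)chromone. The chromone comes from 2,4-dihydroxyacetophenone by way of an enaminone and an iodocyclisation.
5. Ring B comes from O-benzylisovanillin by Baeyer–Villiger oxidation, MOM protection, directed ortho-metalation/formylation, bromination and borylation, so the two phenol oxygens are different from the first step. Rings A and B are bought as arenes; ring C closes in step 8 and ring D in step 11.

Key step: step 11

Remark: the target has no stereocentre, and its only non-aromatic C=C lies inside a six-membered ring, so no stereocontrol is needed. O-benzylisovanillin, 2,4-dihydroxyacetophenone and 2-methylprop-1-enylboronic acid are taken as commercial.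

## Route

Step 1
Reactants: 1 3-(benzyloxy)-4-methoxybenzaldehyde
Product: 3 3-(benzyloxy)-4-methoxyphenol, via aryl formate 2 (not isolated)
Conditions: mCPBA (1.3 equiv), CH2Cl2, 0 °C to rt; then K2CO3 (0.2 equiv), MeOH, rt
Reagents that add atoms: mCPBA, O=C(OO)c1cccc(Cl)c1
Why: In this Baeyer–Villiger oxidation the electron-rich aryl group (para-OMe) migrates in preference to hydride and the formate is removed by mild methanolysis, which installs the future 2'-oxygen while the future 4'-oxygen stays benzylated.

Step 2
Reactants: 3 3-(benzyloxy)-4-methoxyphenol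
Product: 4 2-(benzyloxy)-1-methoxy-4-(methoxymethoxy)benzene
Conditions: MOMCl, iPr2NEt, CH2Cl2, 0 °C to rt
Reagents that add atoms: chloromethyl methyl ether (MOMCl), COCCl
Why: This is a standard O-alkylation of a phenol, and MOM is chosen because it directs ortho-metalation, survives base, palladium catalysis and H2, and later leaves under acid mild enough for a 2,2-dimethylchromene.

Step 3
Reactants: 4 2-(benzyloxy)-1-methoxy-4-(methoxymethoxy)benzene
Product: 6 2-(benzyloxy)-3-methoxy-6-(methoxymethoxy)benzaldehyde, via aryllithium 5 (not isolated)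
Conditions: n-BuLi, TMEDA, THF, -20 to 0 °C; DMF, 0 °C to rt; then H2O
Reagents that add atoms: N,N-dimethylformamide, CN(C)C=O
Why: In this directed ortho-metalation the OMOM and OBn groups cooperate to place lithium on the CH between them, and the DMF quench should give the aldehyde at the future C3'.

Step 4
Reactants: 6 2-(benzyloxy)-3-methoxy-6-(methoxymethoxy)benzaldehyde
Product: 7 2-(benzyloxy)-5-bromo-3-methoxy-6-(methoxymethoxy)benzaldehyde
Conditions: NBS, MeCN, 0 °C to rt, dark
Reagents that add atoms: N-bromosuccinimide, O=C1CCC(=O)N1Br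
Why: In this electrophilic aromatic bromination C5 is ortho to OMOM, para to OBn and meta to CHO, whereas C4 is activated only by OMe and lies para to the deactivating formyl group.

Step 5
Reactants: 7 2-(benzyloxy)-5-bromo-3-methoxy-6-(methoxymethoxy)benzaldehyde
Product: 8 2-(benzyloxy)-3-methoxy-6-(methoxymethoxy)-5-(4,4,5,5-tetramethyl-1,3,2-dioxaborolan-2-yl)benzaldehyde
Conditions: B2pin2, Pd(dppf)Cl2 (5 mol %), KOAc, 1,4-dioxane, 90 °C
Reagents that add atoms: bis(pinacolato)diboron, CC1(C)OB(OC1(C)C)B1OC(C)(C)C(C)(C)O1
Why: The Miyaura borylation uses only the weak base acetate and therefore tolerates the aldehyde, the acetal and the benzyl ether.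

Step 6
Reactants: 9 2,4-dihydroxyacetophenone
Product: 10 1-[2-hydroxy-4-(methoxymethoxy)phenyl]ethan-1-one
Conditions: MOMCl (1.1 equiv), K2CO3, acetone, rt
Reagents that add atoms: chloromethyl methyl ether (MOMCl), COCCl
Why: This O-alkylation is selective because the 2-OH is tied up in a hydrogen bond to the ketone, so only the more acidic and accessible 4-OH should react.

Step 7
Reactants: 10 1-[2-hydroxy-4-(methoxymethoxy)phenyl]ethan-1-one
Product: 11 (E)-3-(dimethylamino)-1-[2-hydroxy-4-(methoxymethoxy)phenyl]prop-2-en-1-one
Conditions: DMF-DMA, toluene, 95 °C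
Reagents that add atoms: N,N-dimethylformamide dimethyl acetal, COC(OC)N(C)C
Why: Condensation of the methyl ketone with the amide acetal gives the enaminone, which adopts the E geometry as the thermodynamically favoured push–pull alkene and carries the future C2 of ring C.

Step 8
Reactants: 11 (E)-3-(dimethylamino)-1-[2-hydroxy-4-(methoxymethoxy)phenyl]prop-2-en-1-one
Product: 12 3-iodo-7-(methoxymethoxy)-4H-chromen-4-one
Conditions: I2, pyridine, CHCl3, rt
Reagents that add atoms: iodine, II
Why: In this iodocyclisation of an ortho-hydroxyaryl enaminone, alpha-iodination gives an iminium ion that the phenol attacks, loss of dimethylamine closes ring C, and pyridine buffers the acid so the MOM ether survives.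

Step 9
Reactants: 8 2-(benzyloxy)-3-methoxy-6-(methoxymethoxy)-5-(4,4,5,5-tetramethyl-1,3,2-dioxaborolan-2-yl)benzaldehyde; 12 3-iodo-7-(methoxymethoxy)-4H-chromen-4-one
Product: 13 2-(benzyloxy)-3-methoxy-6-(methoxymethoxy)-5-[7-(methoxymethoxy)-4-oxo-4H-chromen-3-yl]benzaldehyde
Conditions: Pd(dppf)Cl2 (5 mol %), Na2CO3, DME/H2O, 80 °C
Reagents that add atoms: none
Why: Suzuki–Miyaura coupling of a 3-iodochromone with an arylboronate is the standard way to form the isoflavone C3–C1' bond, and carbonate is mild enough for ring C and the aldehyde.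

Step 10
Reactants: 13 2-(benzyloxy)-3-methoxy-6-(methoxymethoxy)-5-[7-(methoxymethoxy)-4-oxo-4H-chromen-3-yl]benzaldehyde
Product: 14 2-hydroxy-3-methoxy-6-(methoxymethoxy)-5-[7-(methoxymethoxy)-4-oxo-4H-chromen-3-yl]benzaldehyde
Conditions: H2 (1 atm), 10% Pd/C, EtOAc, rt, stopped at consumption of 13
Reagents that add atoms: none
Why: Hydrogenolysis of the aryl benzyl ether should be faster than reduction of the doubly ortho-oxygenated aldehyde or of the trisubstituted C2=C3 bond of ring C, and the MOM acetals are inert, so only the 4'-OH is freed.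

Step 11
Reactants: 14 2-hydroxy-3-methoxy-6-(methoxymethoxy)-5-[7-(methoxymethoxy)-4-oxo-4H-chromen-3-yl]benzaldehyde; 15 2-methylprop-1-en-1-ylboronic acid
Product: 18 3-[8-methoxy-5-(methoxymethoxy)-2,2-dimethyl-2H-chromen-6-yl]-7-(methoxymethoxy)-4H-chromen-4-one, via Petasis allylic amine 16 (not isolated), via ortho-quinone methide 17 (not isolated)
Conditions: 15 (1.5 equiv), Bn2NH (0.4 equiv), 1,4-dioxane, 90 °C
Reagents that add atoms: none
Why: Dibenzylamine condenses with the C3' aldehyde to an iminium ion, the adjacent C4' phenol binds 15 as a tetracoordinate boronate, and the isobutenyl group migrates intramolecularly from boron to the iminium carbon, which forms the C4''–C3'' bond of 16. At 90 °C the electron-rich ring B expels the protonated amine to give the (Z)-ortho-quinone methide 17, whose oxatriene O=C4'–C3'=C4''H–C3''H=C2''Me2 undergoes a thermal disrotatory oxa-6π electrocyclisation that forms the O–C2'' bond, leaves the double bond at C3''=C4'' and re-aromatises ring B, which drives the sequence forward and returns the amine for turnover. The closest known reaction type is the amine-catalysed Petasis borono-Mannich condensation of salicylaldehydes with alkenylboronic acids to give 2H-chromenes. The one ring closed, six-membered ring D, closes by 6π electrocyclisation (formally 6-endo), and no stereocentre remains because the centre of 16 is erased in 17 and C2'' carries two methyl groups. The step needs closure on O4' and not on O2' or O7, which is secured because only O4' is free, and alkenyl transfer needs a free phenol ortho to the iminium carbon. It also needs the amine to engage the aldehyde and not C2 of ring C, which the bulky, weakly nucleophilic and substoichiometric dibenzylamine favours, and any reversible opening of ring C would re-close under the acid of step 12.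

Step 12
Reactants: 18 3-[8-methoxy-5-(methoxymethoxy)-2,2-dimethyl-2H-chromen-6-yl]-7-(methoxymethoxy)-4H-chromen-4-one
Product: 19 7-hydroxy-3-(5-hydroxy-8-methoxy-2,2-dimethyl-2H-chromen-6-yl)-4H-chromen-4-one
Conditions: HCl (cat., 1.25 M in MeOH), MeOH/THF, 45 °C
Reagents that add atoms: none
Why: Acid-catalysed transacetalisation removes both aryl MOM ethers under conditions commonly tolerated by 2,2-dimethylchromenes and 2'-hydroxyisoflavones.

## Compound list

1 | 3-(benzyloxy)-4-methoxybenzaldehyde | COc1ccc(C=O)cc1OCc1ccccc1 | starting material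
2 | 3-(benzyloxy)-4-methoxyphenyl formate | COc1ccc(OC=O)cc1OCc1ccccc1 | intermediate
3 | 3-(benzyloxy)-4-methoxyphenol | COc1ccc(O)cc1OCc1ccccc1 | intermediate
4 | 2-(benzyloxy)-1-methoxy-4-(methoxymethoxy)benzene | COCOc1ccc(OC)c(OCc2ccccc2)c1 | intermediate
5 | [2-(benzyloxy)-3-methoxy-6-(methoxymethoxy)phenyl]lithium | [Li]c1c(OCOC)ccc(OC)c1OCc1ccccc1 | intermediate
6 | 2-(benzyloxy)-3-methoxy-6-(methoxymethoxy)benzaldehyde | COCOc1ccc(OC)c(OCc2ccccc2)c1C=O | intermediate
7 | 2-(benzyloxy)-5-bromo-3-methoxy-6-(methoxymethoxy)benzaldehyde | COCOc1c(Br)cc(OC)c(OCc2ccccc2)c1C=O | intermediate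
8 | 2-(benzyloxy)-3-methoxy-6-(methoxymethoxy)-5-(4,4,5,5-tetramethyl-1,3,2-dioxaborolan-2-yl)benzaldehyde | COCOc1c(B2OC(C)(C)C(C)(C)O2)cc(OC)c(OCc2ccccc2)c1C=O | intermediate
9 | 2,4-dihydroxyacetophenone | CC(=O)c1ccc(O)cc1O | starting material
10 | 1-[2-hydroxy-4-(methoxymethoxy)phenyl]ethan-1-one | CC(=O)c1ccc(OCOC)cc1O | intermediate
11 | (E)-3-(dimethylamino)-1-[2-hydroxy-4-(methoxymethoxy)phenyl]prop-2-en-1-one | CN(C)/C=C/C(=O)c1ccc(OCOC)cc1O | intermediate
12 | 3-iodo-7-(methoxymethoxy)-4H-chromen-4-one | COCOc1ccc2c(c1)occ(I)c2=O | intermediate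
13 | 2-(benzyloxy)-3-methoxy-6-(methoxymethoxy)-5-[7-(methoxymethoxy)-4-oxo-4H-chromen-3-yl]benzaldehyde | COCOc1ccc2c(c1)occ(-c1cc(OC)c(OCc3ccccc3)c(C=O)c1OCOC)c2=O | intermediate
14 | 2-hydroxy-3-methoxy-6-(methoxymethoxy)-5-[7-(methoxymethoxy)-4-oxo-4H-chromen-3-yl]benzaldehyde | COCOc1ccc2c(c1)occ(-c1cc(OC)c(O)c(C=O)c1OCOC)c2=O | intermediate
15 | 2-methylprop-1-en-1-ylboronic acid | CC(C)=CB(O)O | starting material
16 | 3-{3-[1-(dibenzylamino)-3-methylbut-2-en-1-yl]-4-hydroxy-5-methoxy-2-(methoxymethoxy)phenyl}-7-(methoxymethoxy)-4H-chromen-4-one (racemic, transient) | COCOc1ccc2c(c1)occ(-c1cc(OC)c(O)c(C(C=C(C)C)N(Cc3ccccc3)Cc3ccccc3)c1OCOC)c2=O | intermediate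
17 | (Z)-ortho-quinone methide: 3-[5-methoxy-2-(methoxymethoxy)-3-(3-methylbut-2-en-1-ylidene)-4-oxocyclohexa-1,5-dien-1-yl]-7-(methoxymethoxy)-4H-chromen-4-one, alkenyl group cis to the ring C=O | COCOc1ccc2c(c1)occ(C1=C(OCOC)/C(=C/C=C(C)C)C(=O)C(OC)=C1)c2=O | intermediate
18 | 3-[8-methoxy-5-(methoxymethoxy)-2,2-dimethyl-2H-chromen-6-yl]-7-(methoxymethoxy)-4H-chromen-4-one | COCOc1ccc2c(c1)occ(-c1cc(OC)c3c(c1OCOC)C=CC(C)(C)O3)c2=O | intermediate
19 | 7-hydroxy-3-(5-hydroxy-8-methoxy-2,2-dimethyl-2H-chromen-6-yl)-4H-chromen-4-one | COc1cc(-c2coc3cc(O)ccc3c2=O)c(O)c2c1OC(C)(C)C=C2 | target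

## Step count and risks

Total step count: 12. Longest linear sequence: 9 steps (steps 1–5, then 9–12). Steps 6–8 form the convergent ring A/C branch.

**Steps most likely to fail**

1. **Step 11.** Iminium formation at the di-ortho-substituted, electron-rich aldehyde may be slow. Protodeboronation of the alkenylboronic acid and amine-induced opening of ring C could then compete with the cascade.
   Fallback, from 14 back to 18: the same two bonds are made by a polar route free of amine and boron. The phenol of 14 is deprotonated with NaH in DMF and heated with (2-methylprop-1-en-1-yl)triphenylphosphonium bromide. Oxa-Michael addition of the phenoxide to the beta-carbon of the vinylphosphonium salt should give the ether-linked phosphorus ylide F1. This ylide closes on the neighbouring formyl group by intramolecular Wittig olefination and gives 18. The method is the known vinylphosphonium annulation of salicylaldehydes to 2H-chromenes.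

2. **Step 10.** Saturation of the C2=C3 bond of ring C or reduction of the formyl group may compete with O-benzyl cleavage on palladium.
   Fallback, from 6 back to 14: the benzyl group is removed before any halide or chromone is present.
   - Hydrogenolysis of 6 (H2, Pd/C, EtOAc) should give 2-hydroxy-3-methoxy-6-(methoxymethoxy)benzaldehyde F2.
   - NBS bromination, now also directed para to the free phenol, should give 3-bromo-6-hydroxy-5-methoxy-2-(methoxymethoxy)benzaldehyde F3.
   - Miyaura borylation (B2pin2, Pd(dppf)Cl2, KOAc) should give 6-hydroxy-5-methoxy-2-(methoxymethoxy)-3-(4,4,5,5-tetramethyl-1,3,2-dioxaborolan-2-yl)benzaldehyde F4.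
   - Suzuki–Miyaura coupling of F4 with 12, with one extra equivalent of Na2CO3 for the phenol, rejoins the route at 14.

3. **Step 9.** Protodeboronation of the ortho-alkoxy boronate and base-induced opening of the pyranone ring of the iodide may outrun transmetalation in the aqueous basic medium.
   Fallback, from 12 and 7 back to 13 (step 5 is skipped): the polarity of the partners is reversed under anhydrous, base-free conditions. Zinc insertion into 12 (Zn dust, LiCl, THF) should give the chromon-3-ylzinc iodide F5. Negishi coupling of F5 with bromide 7 (Pd(OAc)2, SPhos, THF, 50 °C) tolerates the aldehyde and should give 13.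

## Further compounds

F1 | step 11 | 2-{[2-methyl-1-(triphenyl-λ5-phosphanylidene)propan-2-yl]oxy}-3-methoxy-6-(methoxymethoxy)-5-[7-(methoxymethoxy)-4-oxo-4H-chromen-3-yl]benzaldehyde (ylide, not isolated) | COCOc1ccc2c(c1)occ(-c1cc(OC)c(OC(C)(C)C=P(c3ccccc3)(c3ccccc3)c3ccccc3)c(C=O)c1OCOC)c2=O
F2 | step 10 | 2-hydroxy-3-methoxy-6-(methoxymethoxy)benzaldehyde | COCOc1ccc(OC)c(O)c1C=O
F3 | step 10 | 3-bromo-6-hydroxy-5-methoxy-2-(methoxymethoxy)benzaldehyde | COCOc1c(Br)cc(OC)c(O)c1C=O
F4 | step 10 | 6-hydroxy-5-methoxy-2-(methoxymethoxy)-3-(4,4,5,5-tetramethyl-1,3,2-dioxaborolan-2-yl)benzaldehyde | COCOc1c(B2OC(C)(C)C(C)(C)O2)cc(OC)c(O)c1C=O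
F5 | step 9 | [7-(methoxymethoxy)-4-oxo-4H-chromen-3-yl]zinc iodide | COCOc1ccc2c(c1)occ([Zn]I)c2=O
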